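**Plan**
- Last cut: the aryl ether C11–O (Mitsunobu with umbelliferone). C11 is traced back to the C9 carbonyl of a carvone-derived ring B (methylenation, then hydroboration).
- Ring A is cut at C1–C2 and C3–C4. What allows this: the C2–C3 glycol lies between C4, a gem-dimethyl carbon that is the tertiary radical of an isopropenyl group, and C1, a bare CH2 on quaternary C10 that can enter as an aldehyde sulfonylhydrazone (radical acceptor, then loss of sulfinate and N2). The glycol itself is vinylene carbonate.
- Forward: (S)-carvone gives ring B with C5; C10 is made quaternary (CH3, then CH2OH → CHO → hydrazone); one radical [4+2] annulation closes ring A; C3 is inverted by oxidation/reduction; C9=O → C11 → coumarin ether.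
- Stereochemistry: C5 from (S)-carvone; C10 by enolate alkylation anti to isopropenyl; C2 in the annulation (cis-fused carbonate, O equatorial); C3 by axial hydride delivery to the 3-ketone; C9 by hydroboration anti to the axial C10 methyl.

Key step: step 5

Remark on the chemistry: drimane numbering is used for all intermediates (ring A: C1–C5 and C10; ring B: C5–C10; C11 on C9, C12 on C8, C13/C14 on C4, C15 on C10), faces are given as cis or trans to the C10 methyl, and all starting materials are taken to be commercial.

**Step 1**
Reactants: 1 (S)-(+)-carvone
Product: 2 6-methylcarvone (both epimers at the methyl-bearing carbon)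
Conditions: LiN(iPr)2, THF, −78 °C; MeI, −78 °C to 0 °C
Reagents that add atoms: iodomethane, CI
Why: Kinetic deprotonation of the enone at its only saturated α-carbon (future C10) and SN2 methylation of the lithium enolate (enolate alkylation) should give 2; the configuration at this carbon does not matter because step 2 passes through the same planar enolate.

**Step 2**
Reactants: 2 6-methylcarvone
Product: 3 6-(hydroxymethyl)-6-methylcarvone (CH2OH trans to isopropenyl)
Conditions: LiN(iPr)2, THF, −78 °C to −40 °C; CH2O (gas, from cracked paraformaldehyde), −78 °C; then AcOH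
Reagents that add atoms: formaldehyde, C=O
Why: The tetrasubstituted enolate should add to monomeric formaldehyde (aldol-type hydroxymethylation) on the face anti to the neighbouring isopropenyl group on C5, which sets C10 with CH2OH (future C1) trans and CH3 cis to the isopropenyl group.

**Step 3**
Reactants: 3 6-(hydroxymethyl)-6-methylcarvone
Product: 4 6-formyl-6-methylcarvone (CHO trans to isopropenyl)
Conditions: Dess–Martin periodinane, CH2Cl2, 0 °C to rt
Reagents that add atoms: none
Why: Dess–Martin oxidation of the primary neopentyl alcohol under non-basic conditions should give the non-enolisable aldehyde without retro-aldol loss of formaldehyde.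

**Step 4**
Reactants: 4 6-formyl-6-methylcarvone
Product: 5 (E)-N-tosylhydrazone of 4 at the aldehyde carbon C1
Conditions: TsNHNH2, EtOH, rt
Reagents that add atoms: p-toluenesulfonyl hydrazide, NNS(=O)(=O)c1ccc(C)cc1
Why: Hydrazone formation should be selective for the aldehyde because the C9 ketone is conjugated and flanked by quaternary C10; it turns C1 into a radical acceptor that can later lose nitrogen.

**Step 5**
Reactants: 5 N-tosylhydrazone, 6 vinylene carbonate
Product: 9 2,3-cis-dihydroxy-11-nordrim-7-en-9-one (both OH trans to the C10 methyl), via ring A hydrazide 7 (not isolated), via cyclic carbonate 8 (not isolated)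
Conditions: Fe(acac)3 (30 mol %), PhSiH3, 6 (15 equiv), EtOH–THF, 60 °C, 5 added slowly; then K2CO3, MeOH, 60 °C
Reagents that add atoms: none
Why: Proposed new method: iron hydride (from Fe(acac)3 and PhSiH3) transfers a hydrogen atom to the CH2 end of the isopropenyl group, the tertiary C4 radical adds to vinylene carbonate 6 (C3–C4, Giese-type), the nucleophilic dioxolanonyl radical at C2 attacks the hydrazone carbon C1 (C1–C2), the hydrazinyl radical is reduced to hydrazide 7, and base then expels sulfinate and N2 (Caglioti-type alkyldiazene decomposition) to leave C1 as CH2 in 8 before methanolysis frees diol 9. The closest known reaction types are the iron-hydride reductive olefin–hydrazone coupling with traceless sulfonylhydrazones, iron-hydride Giese additions of tertiary radicals, and radical cyclisations onto sulfonyl- or aziridinyl-hydrazones; only their union into a formal radical [4+2] annulation is new. Ring A closes in the 6-exo-trig mode on the C=N bond through a chair in which the ring B bonds C10–C1 and C5–C4 are both equatorial; the carbonate ring is not closed here but comes in with 6. C2 is set by the cis fusion that the five-membered carbonate enforces (C1–C2 forms on the same face as C3–C4), and the C3 configuration is that of the only adduct radical that can cyclise without forcing O–C2 into the axial site between the axial methyl groups on C4 and C10, so both oxygens end trans to the C10 methyl. The step needs hydrogen-atom transfer to the 1,1-disubstituted alkene only (the conjugated, trisubstituted C7=C8 is a poor hydrogen-atom acceptor) and trapping by 6 faster than radical reduction or capture by a second molecule, which the large excess of 6 and the slow addition of 5 should secure; the C9 carbonyl is also within 6-exo reach but is a far poorer radical acceptor than the C=N bond.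

**Step 6**
Reactants: 9 2,3-cis-dihydroxy-11-nordrim-7-en-9-one
Product: 10 2-O-methoxymethyl ether of 9 (3-OH free)
Conditions: MOMCl, iPr2NEt, CH2Cl2, 0 °C to rt
Reagents that add atoms: chloromethyl methyl ether, COCCl
Why: Alkylation of the less hindered equatorial 2-OH (MOM protection) should leave the axial 3-OH, shielded by the C4 gem-dimethyl group, free for the inversion sequence.

**Step 7**
Reactants: 10 2-O-methoxymethyl ether
Product: 11 2-(methoxymethoxy)-11-nordrim-7-ene-3,9-dione
Conditions: Dess–Martin periodinane, CH2Cl2, rt
Reagents that add atoms: none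
Why: Dess–Martin oxidation of the axial secondary alcohol should give the 3-ketone and so erase the C3 configuration, while C2, now α to the ketone, already holds its more stable equatorial configuration.

**Step 8**
Reactants: 11 2-(methoxymethoxy)-11-nordrim-7-ene-3,9-dione
Product: 12 3-hydroxy-2-(methoxymethoxy)-11-nordrim-7-en-9-one (3-OH equatorial and trans to O2)
Conditions: NaBH4, MeOH–CH2Cl2, −40 °C
Reagents that add atoms: none
Why: Borohydride reduction should deliver hydride to C3 along the axial path on the face anti to the axial methyl groups of C4 and C10, giving the equatorial 3-OH, while the conjugated C9 ketone between C10 and C8 should react much more slowly at low temperature.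

**Step 9**
Reactants: 12 3-hydroxy-2-(methoxymethoxy)-11-nordrim-7-en-9-one
Product: 13 2-(methoxymethoxy)drima-7,9(11)-dien-3-ol
Conditions: Ph3PCH3Br, KOtBu, toluene, 80 °C
Reagents that add atoms: methyltriphenylphosphonium bromide, C[P+](c1ccccc1)(c1ccccc1)c1ccccc1.[Br-]
Why: Wittig methylenation of the only remaining carbonyl should give the 7,9(11)-diene; one equivalent of ylide is spent on the free 3-OH, which is regenerated on work-up.

**Step 10**
Reactants: 13 2-(methoxymethoxy)drima-7,9(11)-dien-3-ol
Product: 15 2-(methoxymethoxy)drim-7-ene-3,11-diol (C11 cis to the C10 methyl), via B-alkyl-9-borabicyclononane 14 (not isolated)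
Conditions: 9-BBN, THF, 0 to 50 °C; then NaOH, H2O2, H2O, 0 °C to rt
Reagents that add atoms: hydrogen peroxide, OO
Why: Hydroboration–oxidation: the bulky borane should add to terminal C11 of the exocyclic alkene and deliver hydrogen to C9 on the face anti to the axial C10 methyl, which sets C9 with C11 cis to that methyl, and should leave the trisubstituted C7=C8 alone.

**Step 11**
Reactants: 15 2-(methoxymethoxy)drim-7-ene-3,11-diol, 16 umbelliferone
Product: 17 2-O-methoxymethyl ether of the target
Conditions: PPh3, DIAD, THF, 0 °C to rt
Reagents that add atoms: none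
Why: Mitsunobu etherification should couple the primary C11–OH with the acidic phenol of 16, while the secondary 3-OH next to the gem-dimethyl carbon is too hindered to be activated; no stereocentre is touched.

**Step 12**
Reactants: 17 2-O-methoxymethyl ether of the target
Product: 18 target
Conditions: HCl (cat.), MeOH, 40 °C
Reagents that add atoms: none
Why: Acid-catalysed acetal exchange with methanol (MOM cleavage) should free the 2-OH without affecting the aryl ether, the lactone or the C7=C8 alkene.

**Compound list**
1 | (S)-(+)-carvone, (5S)-2-methyl-5-(prop-1-en-2-yl)cyclohex-2-en-1-one | CC1=CC[C@@H](CC1=O)C(C)=C | starting material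
2 | 6-methylcarvone, (5S)-2,6-dimethyl-5-(prop-1-en-2-yl)cyclohex-2-en-1-one, both epimers at C6 (drimane C10) | CC1=CC[C@@H](C(C)C1=O)C(C)=C | intermediate
3 | 6-(hydroxymethyl)-6-methylcarvone; CH2OH (future C1) trans and CH3 (C15) cis to the isopropenyl group | CC1=CC[C@@H]([C@@](C)(CO)C1=O)C(C)=C | intermediate
4 | 6-formyl-6-methylcarvone; CHO (C1) trans to the isopropenyl group | CC1=CC[C@@H]([C@@](C)(C=O)C1=O)C(C)=C | intermediate
5 | (E)-N-tosylhydrazone of 4 at the aldehyde carbon C1 | CC1=CC[C@@H]([C@@](C)(/C=N/NS(=O)(=O)c2ccc(C)cc2)C1=O)C(C)=C | intermediate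
6 | vinylene carbonate (1,3-dioxol-2-one) | O=C1OC=CO1 | starting material
7 | ring A hydrazide: cis-2,3-carbonate of 11-nordrim-7-en-9-one with NHNHTs on C1 (C1 configuration undefined); trans ring fusion, both O trans to the C10 methyl | CC1=CC[C@@H]2C(C)(C)[C@H]3OC(=O)O[C@H]3C(NNS(=O)(=O)c3ccc(C)cc3)[C@@]2(C)C1=O | intermediate
8 | cyclic carbonate of 2,3-cis-dihydroxy-11-nordrim-7-en-9-one; trans ring fusion, both O trans to the C10 methyl | CC1=CC[C@@H]2C(C)(C)[C@H]3OC(=O)O[C@H]3C[C@@]2(C)C1=O | intermediate
9 | 2,3-cis-dihydroxy-11-nordrim-7-en-9-one; 2-OH equatorial, 3-OH axial, both trans to the C10 methyl; H5 trans to the C10 methyl | CC1=CC[C@@H]2C(C)(C)[C@@H](O)[C@@H](O)C[C@@]2(C)C1=O | intermediate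
10 | 2-O-methoxymethyl ether of 9; axial 3-OH free | CC1=CC[C@@H]2C(C)(C)[C@@H](O)[C@@H](OCOC)C[C@@]2(C)C1=O | intermediate
11 | 2-(methoxymethoxy)-11-nordrim-7-ene-3,9-dione; 2-OMOM equatorial, trans to the C10 methyl | CC1=CC[C@@H]2C(C)(C)C(=O)[C@@H](OCOC)C[C@@]2(C)C1=O | intermediate
12 | 3-hydroxy-2-(methoxymethoxy)-11-nordrim-7-en-9-one; 3-OH equatorial, cis to the C10 methyl, trans to 2-OMOM | CC1=CC[C@@H]2C(C)(C)[C@H](O)[C@@H](OCOC)C[C@@]2(C)C1=O | intermediate
13 | 2-(methoxymethoxy)drima-7,9(11)-dien-3-ol; ring A as in 12 | CC1=CC[C@@H]2C(C)(C)[C@H](O)[C@@H](OCOC)C[C@@]2(C)C1=C | intermediate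
14 | C11 B-alkyl-9-borabicyclo[3.3.1]nonane of 13; H9 trans to the C10 methyl | CC1=CC[C@@H]2C(C)(C)[C@H](O)[C@@H](OCOC)C[C@@]2(C)[C@@H]1CB1C2CCCC1CCC2 | intermediate
15 | 2-(methoxymethoxy)drim-7-ene-3,11-diol; C11 cis to the C10 methyl | CC1=CC[C@@H]2C(C)(C)[C@H](O)[C@@H](OCOC)C[C@@]2(C)[C@@H]1CO | intermediate
16 | umbelliferone (7-hydroxy-2H-chromen-2-one) | Oc1ccc2ccc(=O)oc2c1 | starting material
17 | 7-O-(C11) umbelliferone ether of 15 (2-O-MOM ether of the target) | CC1=CC[C@@H]2C(C)(C)[C@H](O)[C@@H](OCOC)C[C@@]2(C)[C@@H]1COc1ccc2ccc(=O)oc2c1 | intermediate
18 | target: 7-[(2,3-dihydroxydrim-7-en-11-yl)oxy]coumarin with the given configuration | CC1=CC[C@@H]2C(C)(C)[C@H](O)[C@@H](O)C[C@@]2(C)[C@@H]1COc1ccc2ccc(=O)oc2c1 | target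

**Totals**
Total steps: 12. Longest linear sequence: 12 steps (1 to 18).

**Steps most likely to fail**

Step 5 (proposed new method). The hindered tertiary radical may be reduced, or may add to the hydrazone or enone of a second molecule, faster than it adds to vinylene carbonate. The intermolecular addition fixes C3 without a controlling element, so part of the adduct radical may carry the C3 configuration that cannot close ring A and be lost by reduction. The sulfonylhydrazone may also cyclise onto the C9 carbonyl through its N–H before the radical step. Fallback with known chemistry, ring A built bond by bond: from 2, Michael addition of the lithium enolate to acrylonitrile (anti to isopropenyl) gives the 2-cyanoethyl ketone F1. Iron-hydride hydrogen-atom-transfer cyclisation of the isopropenyl-derived radical onto the nitrile (Fe(acac)3, PhSiH3, EtOH, then aqueous acid) gives the 3,9-dione F2. Enolisation toward C2 with KN(SiMe3)2 (the only α-hydrogens of the C3 ketone) and oxidation with 2-(phenylsulfonyl)-3-phenyloxaziridine gives the equatorial 2-hydroxy-3,9-dione F3. Its MOM ether (MOMCl, iPr2NEt) is 11, where the route is rejoined.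

Step 9. The ylide may fail to add to a carbonyl flanked by quaternary C10 and the methyl-bearing C8, and may instead deprotonate C6, the γ-position of the enone. Fallback: from 12, 1,2-addition of Me3SiCH2Li in the presence of CeCl3 (THF, −78 °C) gives the β-hydroxysilane F4, and a separate Peterson elimination (KH, THF) gives 13.

Step 11. Displacement at the β-branched C11 next to quaternary C10 may be slow, so the activated alcohol may be consumed by elimination or by the hydrazine by-product before the phenol attacks. Fallback: from 15, selective sulfonylation of the primary alcohol (TsCl, pyridine) gives the tosylate F5, and SN2 displacement with umbelliferone and Cs2CO3 in DMF at 80 °C gives 17.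

**Further compounds**
F1 | step 5 | 6-(2-cyanoethyl)-6-methylcarvone, cyanoethyl trans to isopropenyl | CC1=CC[C@@H]([C@@](C)(CCC#N)C1=O)C(C)=C
F2 | step 5 | 11-nordrim-7-ene-3,9-dione, trans ring fusion | CC1=CC[C@@H]2C(C)(C)C(=O)CC[C@@]2(C)C1=O
F3 | step 5 | 2-hydroxy-11-nordrim-7-ene-3,9-dione, 2-OH equatorial and trans to the C10 methyl | CC1=CC[C@@H]2C(C)(C)C(=O)[C@@H](O)C[C@@]2(C)C1=O
F4 | step 9 | 9-hydroxy-9-[(trimethylsilyl)methyl] adduct of 12 (C9 configuration undefined) | CC1=CC[C@@H]2C(C)(C)[C@H](O)[C@@H](OCOC)C[C@@]2(C)C1(O)C[Si](C)(C)C
F5 | step 11 | C11 p-toluenesulfonate of 15 | CC1=CC[C@@H]2C(C)(C)[C@H](O)[C@@H](OCOC)C[C@@]2(C)[C@@H]1COS(=O)(=O)c1ccc(C)cc1
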